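(The numbers in the tables come from a simulation on assumed constants; noise was put on by code.)

**Reading the runs.** A leftover of 30% of the X stands in the red run at 2.50 min, and of 12% in the violet run, which was charged with more Z. The red run lost 44.0% of its X by 0.200 min and then 26 percentage points more, so the reaction brakes itself as it goes, the pattern called product inhibition.

all flasks: X 0.10 M

| charge | J | Z | remark | time |
|---|---|---|---|---|
| red | 0.095 M | 0.096 M | run made earlier |  |
| violet | 0.095 M | 0.25 M | run made earlier |  |
| south-west | 0.0950 M | 0.0800 M |  | 2.5 min |
| east | 0.0950 M | 0.120 M |  | 2.5 min |
| south | 0.0950 M | 0.180 M |  | 2.5 min |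

| run | time / min | X / % | G / % |
|---|---|---|---|
| red | 0.200 | 56 | 49 |
| red | 0.333 | 46 | 50 |
| red | 0.500 | 46 | 54 |
| red | 0.833 | 40 | 58 |
| red | 1.50 | 36 | 62 |
| red | 2.50 | 30 | 68 |
| violet | 0.417 | 44 | 62 |
| violet | 0.833 | 29 | 70 |
| violet | 1.33 | 20 | 76 |
| violet | 1.50 | 16 | 81 |
| violet | 2.00 | 18 | 84 |
| violet | 2.50 | 12 | 83 |

(each reading ± 2 percentage points)

- part of the X that has reacted at the end, south-west
- part of the X that has reacted at the end, east
- part of the X that has reacted at the end, south
- what raising the concentration of Z from its lowest to its highest value here does to the part of the X that has reacted (changes below 5 percentage points count as none) (no change / it falls / it rises)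



**Freezing the leftovers.** We write the rate as a constant times the leftovers of X, J and Z, divided by the conversion. Each leftover is its charge, in units of the X charge, minus the X reacted. Over a stretch we freeze their product at its mid-stretch value. Conversion times rate is then steady, so the square of the conversion gains 2 × constant × product × time.

From 0.833 min to 2.50 min the red run climbs from 60.0% to 70.0%, which gives 1.20 /min. Over the same times the violet run climbs from 71.0% to 88.0%, which gives 1.50 /min. A climb of 10 points read with a scatter of 2 points at each end cannot separate these two. Their mean, 1.35 /min, is our brake constant, the rate times the conversion divided by the three leftovers.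

**Two routes.** First, we interpolate the end conversions of the two runs on the logarithm of Z. This gives 66.6% for south-west, 74.2% for east and 81.8% for south, a rise of 15 points.

Second, we interpolate the same way at 0.833 min, which gives 57.9% for south-west and 67.2% for south, and then let the brake constant carry each flask to the end. That gives 65.9% and 83.6%. The second route starts from the same interpolation and takes its mid-stretch leftovers from the first route's end values, so its closeness to the first is no independent check. We commit to the first route, the shorter of the two.

**The forecast.** It says 64%, 74% and 81%, and that the conversion it rises, on the grounds of “a fast burst, then a marked slowdown well before J or Z is used up”. Our south-west number stands above its value.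

**The flask.** South-west gives 67.9%, east 75.1% and south 81.7%, so the conversion it rises by 14 points.

    X + J ⇌ Q + G (K = 0.640, k = 2.80 /M/s)
    J + Q ⇌ D, settled at all times (K = 760 /M)
    Q + Z ⇌ L (K = 4.40 × 10⁵ /M, k = 2.20 /M/s)
    J ⇌ E (K = 25.0, k = 0.00370 /s)

Carried from the south state at 1.25 min, the brake constant gives 81.8% at the end. Run back from there to 1.0 min, it gives 66.6%, where the same flask read at that time stands at 69.4%. The difference in Z is the main reason for the gap between south and south-west, and turning Q into L is part of how it acts: with that step taken away, the gap falls from 14 points to 0 points.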